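**Retrosynthetic overview**
1. Target ⇐ ester reduction (CO2Me → CH2OH) ⇐ cis-2,3-dihydrobenzofuran by catalyst-controlled syn-hydrogenation of a 2-aryl-benzofuran-3-carboxylate (sets C2 and C3).
2. endo,endo-Furofuran ⇐ convex-face silane reduction of a cis-fused bis-hemiketal (sets both ArCH–O centres) ⇐ 1,4-diaryl-2,3-bis(hydroxymethyl)butane-1,4-dione.
3. Benzofuran + diketone ⇐ one threefold DDQ dehydrogenation ⇐ 8–5′ phenol-radical cross-coupling/quinone methide closure of methyl ferulate onto an open-chain 8–8′ tetraol.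
4. Tetraol ⇐ LiAlH4 ⇐ bis-lactone ⇐ 8–8′ oxidative dimerisation of ferulic acid with double quinone methide lactonisation (fixes the C8/C8′ pair, racemic).
5. Ring order: fused bis-lactone (later opened) → dihydrobenzofuran → all three ArC–O centres flattened → furofuran re-closed at the ketal level and reduced → furan ring re-saturated cis. One chiral-phase resolution (furofuran block) and one chiral catalyst (coumaran block) give the single enantiomer.

Assumption (stereochemistry and locants): the SMILES is taken as drawn, i.e. an all-cis (7S,7′S,8S,8′S) furofuran with both aryl groups endo and a (2S,3S) cis-dihydrobenzofuran, not the exo,exo/trans pattern that quinone methide closure gives. C7 = ArCH–O, C8 = ring-fusion CH, C9 = CH2O, with primes for the central unit and double primes for the coumaran unit; racemic compounds are drawn as the enantiomer that leads to the target.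

**Step 1**
Reactants: 1 ferulic acid (2 equiv)
Product: 3 (±)-8–8′ bis-lactone (3R*,3aR*,6R*,6aR*)-3,6-bis(4-hydroxy-3-methoxyphenyl)tetrahydro-1H,3H-furo[3,4-c]furan-1,4-dione, via bis-quinone methide diacid 2 (not isolated)
Conditions: FeCl3·6H2O (20 mol %), O2 (1 atm), acetone–H2O 1:1, 25 °C
Reagents that add atoms: none
Why: Phenol oxidative coupling as in lignan biosynthesis: the ferulate phenoxyl radical dimerises C8–C8′ to the threo bis-quinone methide 2 and each carboxylic acid adds to the opposite quinone methide (double intramolecular oxa-Michael lactonisation), which locks the C8/C8′ pair as the cis ring fusion (racemic) and places both aryl groups exo, a feature erased again in step 4.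

**Step 2**
Reactants: 3 (±)-8–8′ bis-lactone
Product: 4 (±)-tetraol (1R*,2S*,3S*,4R*)-1,4-bis(4-hydroxy-3-methoxyphenyl)-2,3-bis(hydroxymethyl)butane-1,4-diol
Conditions: LiAlH4 (6 equiv), THF, 0 → 65 °C (3 added to the hydride); aqueous potassium sodium tartrate work-up at pH 7
Reagents that add atoms: none
Why: LiAlH4 reduction of both γ-lactones breaks no bond at a stereocentre, so the C8/C8′ pair is carried through, and the neutral work-up prevents acid-induced re-closure of the p-hydroxybenzylic carbinols to the exo,exo-furofuran.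

**Step 3**
Reactants: 4 (±)-tetraol (3 equiv, excess recovered); 5 methyl ferulate (1 equiv)
Product: 7 trans-coumaran ester tetraol methyl trans-5-[(1R*,2S*,3S*,4R*)-1,4-dihydroxy-4-(4-hydroxy-3-methoxyphenyl)-2,3-bis(hydroxymethyl)butyl]-2-(4-hydroxy-3-methoxyphenyl)-7-methoxy-2,3-dihydro-1-benzofuran-3-carboxylate (two racemic diastereomers used together), via quinone methide adduct 6 (not isolated)
Conditions: Ag2O (1.2 equiv), dry acetone, 25 °C, dark; 5 added by syringe pump over 8 h
Reagents that add atoms: none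
Why: Ag2O-mediated 8–5′ oxidative cross-coupling of two phenoxyl radicals (ferulate C8 to the free ortho position of one guaiacyl ring of 4, favoured by slow addition of 5 to excess 4), then re-aromatisation and intramolecular oxa-Michael addition of the phenol to quinone methide 6, closes the dihydrobenzofuran with the usual trans C2/C3 arrangement; neither this nor the carbinol configuration is controlled, because step 4 removes them all.

**Step 4**
Reactants: 7 trans-coumaran ester tetraol
Product: 8 (±)-benzofuran diketone-diol methyl 5-[(2S*,3S*)-4-(4-hydroxy-3-methoxyphenyl)-2,3-bis(hydroxymethyl)-4-oxobutanoyl]-2-(4-hydroxy-3-methoxyphenyl)-7-methoxy-1-benzofuran-3-carboxylate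
Conditions: DDQ (3.3 equiv), 1,4-dioxane, 25 → 90 °C
Reagents that add atoms: none
Why: DDQ dehydrogenation does three jobs at once: it aromatises the phenolic trans-coumaran to the 2-arylbenzofuran-3-carboxylate (quinone methide formation at C2, then loss of H3) and oxidises both electron-rich benzylic carbinols to aryl ketones, so every stereocentre made by quinone methide trapping is flattened while the non-benzylic C8/C8′ pair is untouched.

**Step 5**
Reactants: 8 (±)-benzofuran diketone-diol
Product: 10 endo,endo-furofuran benzofuran ester methyl 2-(4-hydroxy-3-methoxyphenyl)-5-[(1S,3aS,4S,6aS)-4-(4-hydroxy-3-methoxyphenyl)tetrahydro-1H,3H-furo[3,4-c]furan-1-yl]-7-methoxy-1-benzofuran-3-carboxylate, via cis-fused bis-hemiketal 9 (not isolated)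
Conditions: Et3SiH (8 equiv), BF3·OEt2, CH2Cl2–MeCN 3:1, −78 → −40 °C, cold aqueous NaHCO3 quench; enantiomers then separated by preparative SFC on an amylose tris(3,5-dimethylphenylcarbamate) phase
Reagents that add atoms: none
Why: Ionic hydrogenation of a cyclic hemiketal (Et3SiH/BF3·OEt2 reductive deoxygenation): 8 closes to the cis-fused bis-hemiketal 9 and each aryl-stabilised oxocarbenium ion takes hydride on the convex face, anti to the neighbouring ring bond (the kinetic 2,3-cis outcome known for 2-aryltetrahydrofuran lignan hemiketals), so both aryl groups end up endo and C7/C7′ follow from C8/C8′; the electron-poor benzofuran ester is inert, and the racemate is resolved here because the C8/C8′ centres of 10 are no longer next to a carbonyl and cannot epimerise.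

**Step 6**
Reactants: 10 endo,endo-furofuran benzofuran ester (single enantiomer)
Product: 11 cis-coumaran ester methyl (2S,3R)-2-(4-hydroxy-3-methoxyphenyl)-5-[(1S,3aS,4S,6aS)-4-(4-hydroxy-3-methoxyphenyl)tetrahydro-1H,3H-furo[3,4-c]furan-1-yl]-7-methoxy-2,3-dihydro-1-benzofuran-3-carboxylate
Conditions: H2 (80 bar), Ru(cod)(2-methylallyl)2 (5 mol %), chiral imidazolinium salt SINpEt·HBF4 (10 mol %, antipode chosen for the 2S,3R product), KOtBu (15 mol %; catalyst pre-formed), THF–hexane, 40 °C
Reagents that add atoms: none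
Why: Proposed new method: enantioselective hydrogenation of a 2-aryl-benzofuran-3-carboxylate with the chiral Ru–NHC catalyst, the closest known reaction being the Ru–NHC asymmetric hydrogenation of 2-aryl- and 2-alkylbenzofurans; the furan C2=C3 bond is the only non-benzenoid π-bond, both hydrogens come from the metal onto one face (syn addition, hence 2,3-cis by necessity) and the chiral carbene ligand selects the face giving (2S,3R), any wrong-face product being a separable diastereomer because 10 is already enantiopure.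

**Step 7**
Reactants: 11 cis-coumaran ester
Product: 12 target 4-[(2S,3S)-3-(hydroxymethyl)-5-[(1S,3aS,4S,6aS)-4-(4-hydroxy-3-methoxyphenyl)tetrahydro-1H,3H-furo[3,4-c]furan-1-yl]-7-methoxy-2,3-dihydro-1-benzofuran-2-yl]-2-methoxyphenol
Conditions: LiAlH4 (4 equiv), THF, −20 → 0 °C; aqueous potassium sodium tartrate work-up
Reagents that add atoms: none
Why: LiAlH4 ester reduction at low temperature converts CO2Me into CH2OH without touching C2 or C3 (the C3 descriptor changes from R to S only through the priority change), and the non-acidic conditions preserve the acid-labile endo,endo-furofuran and cis-coumaran.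

**Compound list**
1 | ferulic acid, (E)-3-(4-hydroxy-3-methoxyphenyl)prop-2-enoic acid | COc1cc(/C=C/C(=O)O)ccc1O | starting material
2 | bis-quinone methide diacid, (2S*,3S*)-2,3-bis[(3-methoxy-4-oxocyclohexa-2,5-dien-1-ylidene)methyl]butanedioic acid (racemic, drawn 2S,3S) | COC1=CC(=C[C@H](C(=O)O)[C@@H](C(=O)O)C=C2C=CC(=O)C(OC)=C2)C=CC1=O | intermediate (not isolated)
3 | 8–8′ bis-lactone, (3R*,3aR*,6R*,6aR*)-3,6-bis(4-hydroxy-3-methoxyphenyl)tetrahydro-1H,3H-furo[3,4-c]furan-1,4-dione, cis-fused, both aryl groups exo (racemic, drawn 3R,3aR,6R,6aR) | COc1cc([C@@H]2OC(=O)[C@@H]3[C@H]2C(=O)O[C@H]3c2ccc(O)c(OC)c2)ccc1O | intermediate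
4 | tetraol, (1R*,2S*,3S*,4R*)-1,4-bis(4-hydroxy-3-methoxyphenyl)-2,3-bis(hydroxymethyl)butane-1,4-diol (racemic, drawn 1R,2S,3S,4R) | COc1cc([C@H](O)[C@H](CO)[C@@H](CO)[C@@H](O)c2ccc(O)c(OC)c2)ccc1O | intermediate
5 | methyl ferulate, methyl (E)-3-(4-hydroxy-3-methoxyphenyl)prop-2-enoate | COC(=O)/C=C/c1ccc(O)c(OC)c1 | starting material
6 | quinone methide adduct: tetraol 4 carrying, ortho to one phenol, a CH(CO2Me)–CH=(3-methoxy-4-oxocyclohexa-2,5-dien-1-ylidene) group (one stereoisomer drawn) | COc1cc([C@H](O)[C@H](CO)[C@@H](CO)[C@@H](O)c2cc(OC)c(O)c(c2)[C@H](C(=O)OC)C=C2C=CC(=O)C(OC)=C2)ccc1O | intermediate (not isolated)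
7 | trans-coumaran ester tetraol, methyl trans-5-[(1R*,2S*,3S*,4R*)-1,4-dihydroxy-4-(4-hydroxy-3-methoxyphenyl)-2,3-bis(hydroxymethyl)butyl]-2-(4-hydroxy-3-methoxyphenyl)-7-methoxy-2,3-dihydro-1-benzofuran-3-carboxylate (two racemic diastereomers; the 2S,3S-coumaran isomer drawn) | COc1cc([C@H](O)[C@H](CO)[C@@H](CO)[C@@H](O)c2cc(OC)c3c(c2)[C@H](C(=O)OC)[C@@H](c2ccc(O)c(OC)c2)O3)ccc1O | intermediate
8 | benzofuran diketone-diol, methyl 5-[(2S*,3S*)-4-(4-hydroxy-3-methoxyphenyl)-2,3-bis(hydroxymethyl)-4-oxobutanoyl]-2-(4-hydroxy-3-methoxyphenyl)-7-methoxy-1-benzofuran-3-carboxylate (racemic, drawn 2S,3S) | COc1cc(C(=O)[C@H](CO)[C@@H](CO)C(=O)c2cc(OC)c3oc(-c4ccc(O)c(OC)c4)c(C(=O)OC)c3c2)ccc1O | intermediate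
9 | cis-fused bis-hemiketal, methyl 5-[(3aS*,6aS*)-1,4-dihydroxy-4-(4-hydroxy-3-methoxyphenyl)tetrahydro-1H,3H-furo[3,4-c]furan-1-yl]-2-(4-hydroxy-3-methoxyphenyl)-7-methoxy-1-benzofuran-3-carboxylate (hemiketal carbons undefined) | COc1cc(C2(O)OC[C@@H]3[C@H]2COC3(O)c2cc(OC)c4oc(-c5ccc(O)c(OC)c5)c(C(=O)OC)c4c2)ccc1O | intermediate (not isolated)
10 | endo,endo-furofuran benzofuran ester, methyl 2-(4-hydroxy-3-methoxyphenyl)-5-[(1S,3aS,4S,6aS)-4-(4-hydroxy-3-methoxyphenyl)tetrahydro-1H,3H-furo[3,4-c]furan-1-yl]-7-methoxy-1-benzofuran-3-carboxylate (single enantiomer after resolution) | COc1cc([C@H]2OC[C@@H]3[C@H]2CO[C@@H]3c2cc(OC)c4oc(-c5ccc(O)c(OC)c5)c(C(=O)OC)c4c2)ccc1O | intermediate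
11 | cis-coumaran ester, methyl (2S,3R)-2-(4-hydroxy-3-methoxyphenyl)-5-[(1S,3aS,4S,6aS)-4-(4-hydroxy-3-methoxyphenyl)tetrahydro-1H,3H-furo[3,4-c]furan-1-yl]-7-methoxy-2,3-dihydro-1-benzofuran-3-carboxylate (2,3-cis) | COc1cc([C@H]2OC[C@@H]3[C@H]2CO[C@@H]3c2cc(OC)c3c(c2)[C@@H](C(=O)OC)[C@@H](c2ccc(O)c(OC)c2)O3)ccc1O | intermediate
12 | CNP0303197.1, 4-[(2S,3S)-3-(hydroxymethyl)-5-[(1S,3aS,4S,6aS)-4-(4-hydroxy-3-methoxyphenyl)tetrahydro-1H,3H-furo[3,4-c]furan-1-yl]-7-methoxy-2,3-dihydro-1-benzofuran-2-yl]-2-methoxyphenol | COc1cc([C@H]2OC[C@@H]3[C@H]2CO[C@@H]3c2cc(OC)c3c(c2)[C@@H](CO)[C@@H](c2ccc(O)c(OC)c2)O3)ccc1O | target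

**Step count and risks**
Total steps: 7. Longest linear sequence: 7 (1 → 12); methyl ferulate 5 is bought.

Step 3 (cross-coupling) is the least efficient step: homo-dimerisation of 5, 8–O–4′ coupling and side-chain displacement at the p-hydroxybenzylic carbinol all compete. The fallback sets out from 4 and returns at 8, replacing the radical coupling by a polar benzofuran annulation.
- Mono-iodination of 4 ortho to one phenol (N-iodosuccinimide, 1 equiv, MeCN, 0 °C) gives the iodotetraol F1.
- Sonogashira coupling (PdCl2(PPh3)2, CuI, K2CO3, DMF, 50 °C) with 4-ethynyl-2-methoxyphenol F2, itself made from vanillin with dimethyl (1-diazo-2-oxopropyl)phosphonate and K2CO3 in MeOH, gives the 2-alkynylphenol F3.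
- Oxidative methoxycarbonylative cyclisation (PdI2 cat., KI, CO/air, MeOH, 80 °C) gives the benzofuran ester tetraol F4.
- DDQ (2.2 equiv, dioxane) then only has the two benzylic carbinols to oxidise and delivers 8.

Step 4 (threefold DDQ oxidation) may stall at the carbinol on the benzofuran-bearing ring once the coumaran has aromatised, and the β-hydroxy ketones can dehydrate or epimerise to the (2R*,3S*) diketone. The fallback sets out from 4 and returns at 10: oxidise before coupling and carry the furofuran as a ketal.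
- DDQ (2.1 equiv, dioxane, 25 °C) converts the two p-hydroxybenzylic carbinols of 4 into the symmetrical diketone-diol F5.
- HC(OMe)3, MeOH and pyridinium p-toluenesulfonate close it to the bicyclic bis(methyl ketal) F6, whose phenols are again ordinary electron-rich guaiacols.
- Ag2O cross-coupling with 5 as in step 3 gives the coumaran ester bis-ketal F7.
- DDQ (1.1 equiv) now has only the coumaran to dehydrogenate and gives the benzofuran ester bis-ketal F8.
- Et3SiH/BF3·OEt2 as in step 5 reduces both ketal carbons from the convex face and, after the same resolution, returns to 10.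

Step 6 (asymmetric hydrogenation) has no direct precedent for a 3-carboxylate, and the free phenols may slow the catalyst. The fallback sets out from 10 and returns at 11, giving up catalyst control for diastereomer separation. Hydrogenation of enantiopure 10 over Pd/C (H2, 30 bar, EtOAc, 25 °C) adds cis from either face and gives 11 together with its coumaran-antipodal (2R,3S) cis-diastereomer F9 in about equal amounts. Since the furofuran block is already a single enantiomer, these are diastereomers and are separated by chromatography to give 11.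

**Further compounds**
F1 | step 3 | iodotetraol, (1R*,2S*,3S*,4R*)-1-(4-hydroxy-3-iodo-5-methoxyphenyl)-4-(4-hydroxy-3-methoxyphenyl)-2,3-bis(hydroxymethyl)butane-1,4-diol | COc1cc([C@H](O)[C@H](CO)[C@@H](CO)[C@@H](O)c2cc(I)c(O)c(OC)c2)ccc1O
F2 | step 3 | 4-ethynyl-2-methoxyphenol | C#Cc1ccc(O)c(OC)c1
F3 | step 3 | 2-alkynylphenol, tetraol 4 bearing a (4-hydroxy-3-methoxyphenyl)ethynyl group ortho to one phenol | COc1cc([C@H](O)[C@H](CO)[C@@H](CO)[C@@H](O)c2cc(C#Cc3ccc(O)c(OC)c3)c(O)c(OC)c2)ccc1O
F4 | step 3 | benzofuran ester tetraol, methyl 5-[(1R*,2S*,3S*,4R*)-1,4-dihydroxy-4-(4-hydroxy-3-methoxyphenyl)-2,3-bis(hydroxymethyl)butyl]-2-(4-hydroxy-3-methoxyphenyl)-7-methoxy-1-benzofuran-3-carboxylate | COc1cc([C@H](O)[C@H](CO)[C@@H](CO)[C@@H](O)c2cc(OC)c3oc(-c4ccc(O)c(OC)c4)c(C(=O)OC)c3c2)ccc1O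
F5 | step 4 | symmetrical diketone-diol, (2S*,3S*)-1,4-bis(4-hydroxy-3-methoxyphenyl)-2,3-bis(hydroxymethyl)butane-1,4-dione | COc1cc(C(=O)[C@H](CO)[C@@H](CO)C(=O)c2ccc(O)c(OC)c2)ccc1O
F6 | step 4 | bis(methyl ketal), (3aS*,6aS*)-1,4-bis(4-hydroxy-3-methoxyphenyl)-1,4-dimethoxytetrahydro-1H,3H-furo[3,4-c]furan (ketal carbons undefined) | COc1cc(C2(OC)OC[C@@H]3[C@H]2COC3(OC)c2ccc(O)c(OC)c2)ccc1O
F7 | step 4 | coumaran ester bis-ketal, methyl trans-2-(4-hydroxy-3-methoxyphenyl)-5-[(3aS*,6aS*)-4-(4-hydroxy-3-methoxyphenyl)-1,4-dimethoxytetrahydro-1H,3H-furo[3,4-c]furan-1-yl]-7-methoxy-2,3-dihydro-1-benzofuran-3-carboxylate | COc1cc(C2(OC)OC[C@@H]3[C@H]2COC3(OC)c2cc(OC)c3c(c2)[C@H](C(=O)OC)[C@@H](c2ccc(O)c(OC)c2)O3)ccc1O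
F8 | step 4 | benzofuran ester bis-ketal, methyl 2-(4-hydroxy-3-methoxyphenyl)-5-[(3aS*,6aS*)-4-(4-hydroxy-3-methoxyphenyl)-1,4-dimethoxytetrahydro-1H,3H-furo[3,4-c]furan-1-yl]-7-methoxy-1-benzofuran-3-carboxylate | COc1cc(C2(OC)OC[C@@H]3[C@H]2COC3(OC)c2cc(OC)c4oc(-c5ccc(O)c(OC)c5)c(C(=O)OC)c4c2)ccc1O
F9 | step 6 | coumaran-antipodal cis ester, methyl (2R,3S)-2-(4-hydroxy-3-methoxyphenyl)-5-[(1S,3aS,4S,6aS)-4-(4-hydroxy-3-methoxyphenyl)tetrahydro-1H,3H-furo[3,4-c]furan-1-yl]-7-methoxy-2,3-dihydro-1-benzofuran-3-carboxylate | COc1cc([C@H]2OC[C@@H]3[C@H]2CO[C@@H]3c2cc(OC)c3c(c2)[C@H](C(=O)OC)[C@H](c2ccc(O)c(OC)c2)O3)ccc1O
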